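All constants come from no measurement.

Free base is charged at less than the nucleophile, so count the acid before you count the yield.

electrophile 0.020 M; nucleophile 0.800 equiv; free base 0.300 equiv; protic impurity 2.00 mM; time 6.0 d

    electrophile + nucleophile → acid set free + target (k1 = 1.4 /M/h)
    nucleophile + acid set free ⇌ protonated nucleophile, settled at all times (K2 = 58000 /M)
    acid set free + free base ⇌ salt of the base, settled at all times (K3 = 1.0 × 10⁷ /M)
    electrophile + protic impurity → quenched substrate (k4 = 2.8 /M/h)
    free base + target → over-reaction product (k5 = 1.9 /M/h)

* part of the electrophile that has reacted at 6.0 d
* share of the unused nucleophile that is free and not bound as protonated nucleophile, at 6.0 d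

**Bench rule.** Treat the nucleophile as limiting reagent and expect one coupling per nucleophile. This needs free base for every acid set free, but free base over nucleophile is 0.375, so the rule stops working here.

**One nucleophile.** Follow one nucleophile molecule. Free base binds acid 172 times as strongly as the nucleophile does, so while free base lasts, each coupling uses one nucleophile. After that the acid takes a second nucleophile: the constant of the nucleophile's binding times c(nucleophile) is 930 at the start. Add free base to the nucleophile charge and divide by two: this coupling ceiling, my estimate of the part of the electrophile that couples with every acid bound and every free base taking acid, is 55.0%. Add 10.0% for the protic impurity, whose step sets free no acid, and c comes to 65.0%. The half-life of electrophile by the coupling step alone, the other concentrations as charged, is 1.3 d, short against 6.0 d, so as an estimate take the ceiling as reached. This reckoning gives no figure for fr.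

**The forecast.** It gives 62.5% and 10%, since “each coupling also protonates a second nucleophile”. My c is higher.

**At rest?** The flask gives 63.0% and 10.5%, so the forecast holds for this recipe; c moves 5 points at 0.692 equiv or 0.913 equiv of nucleophile, the other amounts and the time held. The flask has not come to rest. At 60.0 d c is 68.7%, a further 5.7 percentage points and past my estimate. Over that stretch the electrophile falls from 37.0% to 31.3%, and acid set free climbs from 1.47 × 10⁻⁴ M to 0.00183 M. The ceiling counts every acid as bound, and this acid set free is not bound.

**Second flask.** Charge 0.034 M of electrophile with the same equivalents: the ceiling stays 55.0%, and the protic impurity's 0.0588 equiv brings c to 60.9%. That flask gives 60.6%.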